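**Retrosynthetic overview**

1. Palisadin B (19) comes from Appel bromination of the C1' alcohol 18, which comes from silyl ether 17. C2–H and the C3=C4 alkene of 17 arise from Luche reduction and reductive allylic transposition of the cyclic β-alkoxy enone 14, whose C3 methyl is put in by iodination and Negishi coupling of 12.
2. Key disconnection and the feature it rests on: in the oxepene ring (O1, C2, C3, C4, C5, C5a, C9a) the bonds O1–C2 and C3–C4 are cut. O1–C9a–C5a–C5–C4 is then the trans-fused γ-lactone 5 on ring A with C4 as its carbonyl, and C1'–C2–C3 is the propargyl silyl ether 8, spliced as an alkyne into the lactone acyl–oxygen bond.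
3. Lactone 5 comes from bromonium-initiated cyclization of homogeranic acid 1 (ring A and the lactone close together; C5a, C7 and C9a set relative to one another). The absolute configuration is secured by separating the (S)-1-phenylethylamides.
4. Ring order: ring A plus γ-lactone (step 1), then enlargement of the lactone to the seven-membered oxepinone (step 5); C2 is the last stereocentre (step 9).

Key step: step 5

Assumption: homogeranic acid (1) is treated as a purchasable compound and MeZnCl as its commercial THF solution; the C4 carbinol of 15 is carried on as whatever epimer mixture forms, because step 9 erases that centre.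

**Route**

Step 1
Reactants: 1 homogeranic acid [(3E)-4,8-dimethylnona-3,7-dienoic acid]
Product: 2 racemic trans-fused bromo γ-lactone rac-(3aS,5S,7aS)-5-bromo-4,4,7a-trimethylhexahydro-1-benzofuran-2(3H)-one
Conditions: Et2SBr·SbCl5Br (1.1 equiv), MeNO2, −25 °C, 10 min; aq. NaHCO3/Na2SO3
Reagents that add atoms: bromodiethylsulfonium bromopentachloroantimonate, CC[S+](Br)CC.Cl[Sb-](Cl)(Cl)(Cl)(Cl)Br
Why: Bromonium-initiated cation–olefin (polyene) cyclization ended by the carboxyl group: a chair transition state with anti addition across the E-trisubstituted alkene should place bromine equatorial at C5 and give the trans ring fusion (C3a–H and the C7a methyl both axial), so the three stereocentres are set relative to one another, as the racemate.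

Step 2
Reactants: 2 racemic bromo γ-lactone; 3 (S)-1-phenylethylamine
Product: 4 N-[(1S)-1-phenylethyl]-2-[(1S,3S,6S)-3-bromo-6-hydroxy-2,2,6-trimethylcyclohexyl]acetamide (separated from its diastereomer)
Conditions: 3, AlMe3, CH2Cl2, 0 → 40 °C; aq. work-up; SiO2 chromatography, then recrystallization
Reagents that add atoms: none
Why: Aluminium amide aminolysis of the lactone (acyl–oxygen cleavage, no stereocentre touched) turns the two enantiomers into diastereomeric hydroxy amides that should be separable, the (1S,3S,6S) series to be identified by X-ray diffraction with bromine as the heavy atom.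

Step 3
Reactants: 4 hydroxy amide
Product: 5 (3aS,5S,7aS)-5-bromo-4,4,7a-trimethylhexahydro-1-benzofuran-2(3H)-one
Conditions: p-TsOH·H2O (1.5 equiv), toluene, 80 °C
Reagents that add atoms: none
Why: Acid-promoted lactonization of a γ-hydroxy amide (N→O acyl transfer): the tertiary hydroxyl attacks the protonated amide and the amine leaves as its ammonium salt, so the C7a–O bond is never broken and the configuration is kept.

Step 4
Reactants: 6 propargyl alcohol; 7 chlorotriisopropylsilane
Product: 8 triisopropyl(prop-2-yn-1-yloxy)silane
Conditions: imidazole, CH2Cl2, 0 → 23 °C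
Reagents that add atoms: none
Why: Standard silylation of a primary alcohol; the bulky silyl ether should survive acetylide formation, iodine/pyridine, the organozinc reagent, borohydride and BF3·OEt2 at −78 °C.

Step 5
Reactants: 5 (3aS,5S,7aS)-bromo γ-lactone; 8 triisopropyl(prop-2-yn-1-yloxy)silane
Product: 12 (5aS,7S,9aS)-7-bromo-6,6,9a-trimethyl-2-[(triisopropylsilyloxy)methyl]-5a,6,7,8,9,9a-hexahydro-1-benzoxepin-4(5H)-one, via lithium acetylide 9 (not isolated), via lithium lactolate 10 (not isolated), via ring-opened alkoxy ynone 11 (not isolated)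
Conditions: 8 (1.15 equiv), n-BuLi (1.1 equiv), THF, −78 °C; then 5, −78 → −20 °C; then t-BuOH (3 equiv), KOt-Bu (0.2 equiv), −20 → 23 °C; pH 7 buffer
Reagents that add atoms: none
Why: Proposed new method: lithium acetylide 9 adds to the lactone carbonyl (C3–C4 bond) to give lactolate 10, which on warming equilibrates with the ring-opened ynone 11 carrying the tertiary C9a alkoxide; this alkoxide adds to the alkyne carbon C2 (O1–C2 bond) while t-BuOH protonates C3, since a seven-membered cyclic allenolate is too strained to accumulate, and the protonation makes the closure irreversible, so the acyl–oxygen bond of the lactone has taken up C2 and C3. The closest known reactions are the opening of lactones by acetylides to hydroxy ynones and the base-promoted 6-endo-dig cyclization of β-hydroxy ynones to dihydropyranones; a one-flask seven-membered version starting from a γ-lactone is not established. The ring closes in the 7-endo-dig mode and no stereocentre is formed; C5a, C7 and C9a lie away from every acidic position, and the equatorial C7 bromide next to the quaternary C6 has neither an antiperiplanar hydrogen for E2 nor an open backside for SN2. The step needs the attack of O1 on C2 to outrun the return to the five-membered lactolate and any second acetylide addition: the lactolate is only a reversible resting state whereas the protonated vinylogous ester cannot revert, t-BuOH destroys the small excess of 9 before the ketone is unmasked, and tert-butoxide is too hindered to add to the ynone itself. The regiochemistry (C2, not C3) follows from the polarity of the ynone.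

Step 6
Reactants: 12 seven-membered β-alkoxy enone
Product: 13 (5aS,7S,9aS)-7-bromo-3-iodo-6,6,9a-trimethyl-2-[(triisopropylsilyloxy)methyl]-5a,6,7,8,9,9a-hexahydro-1-benzoxepin-4(5H)-one
Conditions: I2 (2 equiv), pyridine/CH2Cl2, 23 °C
Reagents that add atoms: iodine, I-I
Why: Electrophilic α-iodination of a vinylogous ester: C3 is the nucleophilic carbon of the enol ether, iodine attacks there and pyridine removes the proton, while the C5 methylene and the silyl ether are not affected.

Step 7
Reactants: 13 α-iodo enone
Product: 14 (5aS,7S,9aS)-7-bromo-3,6,6,9a-tetramethyl-2-[(triisopropylsilyloxy)methyl]-5a,6,7,8,9,9a-hexahydro-1-benzoxepin-4(5H)-one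
Conditions: MeZnCl (2 equiv), Pd(PPh3)4 (5 mol %), THF, 23 → 50 °C
Reagents that add atoms: methylzinc chloride, C[Zn]Cl
Why: Negishi cross-coupling: zerovalent palladium inserts into the activated alkenyl C–I bond much faster than into the hindered secondary alkyl bromide, and the organozinc does not add to the ketone.

Step 8
Reactants: 14 α-methyl β-alkoxy enone
Product: 15 (5aS,7S,9aS)-7-bromo-3,6,6,9a-tetramethyl-2-[(triisopropylsilyloxy)methyl]-4,5,5a,6,7,8,9,9a-octahydro-1-benzoxepin-4-ol
Conditions: NaBH4, CeCl3·7H2O, MeOH, −40 → 0 °C; pH 7 buffer; used crude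
Reagents that add atoms: none
Why: Luche 1,2-reduction: the cerium-modified borohydride adds to the carbonyl of the vinylogous ester and not to its deactivated β-carbon; the new C4 carbinol centre (either epimer acceptable) is erased in step 9.

Step 9
Reactants: 15 allylic alcohol
Product: 17 triisopropyl{[(2R,5aS,7S,9aS)-7-bromo-3,6,6,9a-tetramethyl-2,5,5a,6,7,8,9,9a-octahydro-1-benzoxepin-2-yl]methoxy}silane, via allyl oxocarbenium ion 16 (not isolated)
Conditions: Et3SiH (5 equiv), BF3·OEt2 (2 equiv), CH2Cl2, −78 °C
Reagents that add atoms: none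
Why: Ferrier-type reductive allylic transposition (ionic hydrogenation), as practised on Luche-reduced dihydropyranones: BF3-assisted loss of the C4 hydroxyl gives the O1-stabilised allyl cation 16, Et3SiH delivers hydride to the oxocarbenium carbon C2 so that the alkene ends at C3=C4, and attack on the face opposite the axial C9a methyl (1,3 to C2) should set C2 as R with the silyloxymethyl group cis to that methyl.

Step 10
Reactants: 17 silyl ether
Product: 18 [(2R,5aS,7S,9aS)-7-bromo-3,6,6,9a-tetramethyl-2,5,5a,6,7,8,9,9a-octahydro-1-benzoxepin-2-yl]methanol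
Conditions: Bu4NF, THF, 0 → 23 °C
Reagents that add atoms: none
Why: Fluoride cleavage of the silyl ether; no other group in the molecule responds to Bu4NF under these conditions.

Step 11
Reactants: 18 primary alcohol
Product: 19 Palisadin B, (2R,5aS,7S,9aS)-7-bromo-2-(bromomethyl)-3,6,6,9a-tetramethyl-2,5,5a,6,7,8,9,9a-octahydro-1-benzoxepine
Conditions: CBr4, PPh3, CH2Cl2, 0 °C
Reagents that add atoms: tetrabromomethane, BrC(Br)(Br)Br
Why: Appel reaction: bromide displaces the primary alkoxyphosphonium at C1' by SN2, and the neighbouring C2 stereocentre, the trisubstituted alkene and the ether take no part.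

**Compound list**

1 | homogeranic acid, (3E)-4,8-dimethylnona-3,7-dienoic acid | CC(C)=CCC/C(C)=C/CC(=O)O | starting material
2 | rac-(3aS,5S,7aS)-5-bromo-4,4,7a-trimethylhexahydro-1-benzofuran-2(3H)-one (racemate, one enantiomer drawn) | O=C1C[C@H]2C(C)(C)[C@@H](Br)CC[C@]2(C)O1 | intermediate
3 | (S)-1-phenylethylamine | C[C@H](N)c1ccccc1 | starting material
4 | N-[(1S)-1-phenylethyl]-2-[(1S,3S,6S)-3-bromo-6-hydroxy-2,2,6-trimethylcyclohexyl]acetamide | O=C(N[C@@H](C)c1ccccc1)C[C@H]1C(C)(C)[C@@H](Br)CC[C@]1(C)O | intermediate
5 | (3aS,5S,7aS)-5-bromo-4,4,7a-trimethylhexahydro-1-benzofuran-2(3H)-one | O=C1C[C@H]2C(C)(C)[C@@H](Br)CC[C@]2(C)O1 | intermediate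
6 | propargyl alcohol | C#CCO | starting material
7 | chlorotriisopropylsilane | CC(C)[Si](Cl)(C(C)C)C(C)C | starting material
8 | triisopropyl(prop-2-yn-1-yloxy)silane | C#CCO[Si](C(C)C)(C(C)C)C(C)C | intermediate
9 | lithium acetylide of 8 | [Li]C#CCO[Si](C(C)C)(C(C)C)C(C)C | intermediate (not isolated)
10 | lithium lactolate, adduct of 9 to the carbonyl of 5 (lactol carbon unassigned) | [Li]OC1(C#CCO[Si](C(C)C)(C(C)C)C(C)C)C[C@H]2C(C)(C)[C@@H](Br)CC[C@]2(C)O1 | intermediate (not isolated)
11 | ring-opened ynone with lithium C9a alkoxide, 1-[(1S,3S,6S)-3-bromo-6-(lithiooxy)-2,2,6-trimethylcyclohexyl]-5-(triisopropylsilyloxy)pent-3-yn-2-one | O=C(C#CCO[Si](C(C)C)(C(C)C)C(C)C)C[C@H]1C(C)(C)[C@@H](Br)CC[C@]1(C)O[Li] | intermediate (not isolated)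
12 | (5aS,7S,9aS)-7-bromo-6,6,9a-trimethyl-2-[(triisopropylsilyloxy)methyl]-5a,6,7,8,9,9a-hexahydro-1-benzoxepin-4(5H)-one | O=C1C[C@H]2C(C)(C)[C@@H](Br)CC[C@]2(C)OC(CO[Si](C(C)C)(C(C)C)C(C)C)=C1 | intermediate
13 | 3-iodo derivative of 12 | O=C1C[C@H]2C(C)(C)[C@@H](Br)CC[C@]2(C)OC(CO[Si](C(C)C)(C(C)C)C(C)C)=C1I | intermediate
14 | 3-methyl derivative of 12 | O=C1C[C@H]2C(C)(C)[C@@H](Br)CC[C@]2(C)OC(CO[Si](C(C)C)(C(C)C)C(C)C)=C1C | intermediate
15 | C4 allylic alcohol from 14 (C4 configuration not fixed) | OC1C[C@H]2C(C)(C)[C@@H](Br)CC[C@]2(C)OC(CO[Si](C(C)C)(C(C)C)C(C)C)=C1C | intermediate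
16 | O1-stabilised allyl cation (oxocarbenium at C2, alkene C3=C4) | CC1=CC[C@H]2C(C)(C)[C@@H](Br)CC[C@]2(C)[O+]=C1CO[Si](C(C)C)(C(C)C)C(C)C | intermediate (not isolated)
17 | triisopropyl{[(2R,5aS,7S,9aS)-7-bromo-3,6,6,9a-tetramethyl-2,5,5a,6,7,8,9,9a-octahydro-1-benzoxepin-2-yl]methoxy}silane | CC1=CC[C@H]2C(C)(C)[C@@H](Br)CC[C@]2(C)O[C@H]1CO[Si](C(C)C)(C(C)C)C(C)C | intermediate
18 | [(2R,5aS,7S,9aS)-7-bromo-3,6,6,9a-tetramethyl-2,5,5a,6,7,8,9,9a-octahydro-1-benzoxepin-2-yl]methanol | CC1=CC[C@H]2C(C)(C)[C@@H](Br)CC[C@]2(C)O[C@H]1CO | intermediate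
19 | Palisadin B | CC1=CC[C@H]2C(C)(C)[C@@H](Br)CC[C@]2(C)O[C@H]1CBr | target

**Step count**

Total: 11 steps. Longest linear sequence: 10 steps (steps 1–3 and 5–11, from 1); step 4 is a one-step side branch.

**Steps most likely to fail, with fallbacks**

1. Step 5 (proposed new method). The sequence may stop at the lactol stage, with acetylide addition but no seven-membered closure. The lactone may also be enolized instead of attacked, or the unmasked ketone may take up a second acetylide. The fallback builds the oxepene without an alkyne, by known reactions only. It sets out from lactone 5 and comes back at alcohol 18. Reduction of 5 with i-Bu2AlH (CH2Cl2, −78 °C) gives the lactol F1. Wittig methylenation (Ph3P=CH2, THF) opens it to the tertiary alkenol F2. Its potassium alkoxide (KN(SiMe3)2, THF, −78 °C) is acylated with methacryloyl chloride to the methacrylate F3. Ring-closing metathesis (second-generation Grubbs catalyst, toluene, 80 °C) closes the seven-membered α-methyl unsaturated lactone F4, in which C3(Me)=C4 is already in place. Methylenation of the lactone carbonyl with Cp2TiMe2 (toluene, 70 °C) gives the 2-methylene dienyl ether F5. Hydroboration with 9-BBN and oxidation (NaOH, H2O2) put boron on C1' and hydrogen on C2 from the face away from the C9a methyl, which leads to 18; step 11 then finishes the route.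

2. Step 9. Cation 16 may take up hydride at C4 instead of C2 (giving the 2,3-enol ether and its over-reduction), or on the face of the C9a methyl (giving the C2 epimer). The fallback replaces capture of a free cation by inner-sphere hydride delivery from palladium. It sets out from alcohol 15 and comes back at silyl ether 17. It needs the 4S epimer of 15 (hydroxyl on the face of the C9a methyl), which borohydride attack on the open lower face of C4 should give. That epimer is converted with ClCO2Me/pyridine (CH2Cl2, 0 °C) into the allylic methyl carbonate F6. Pd(OAc)2/PBu3 with HCO2NH4 in THF ionizes F6 with inversion. After loss of CO2, the allylpalladium formate passes hydride to the more substituted allyl terminus C2 on the palladium-bearing lower face (Tsuji formate reduction). Regiochemistry is then fixed by the metal and the C2 configuration is relayed from C4, giving 17.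

3. Step 1. The bromonium ion may be lost to proton elimination, to monocyclic products or to capture before the second ring closes, so that little lactone forms. The fallback uses mercuricyclization, which is less prone to early termination. It sets out from acid 1 and comes back at lactone 2. Treatment of 1 with Hg(OCOCF3)2 (MeNO2, −20 °C), then aq. KBr, should give the racemic organomercurial lactone F7, with mercury equatorial at C5 and the same trans ring fusion. Brominative demercuration (Br2, LiBr, pyridine, 23 °C, in the dark) replaces mercury by bromine with retention and returns to 2.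

**Further compounds**

F1 | step 5 | (3aS,5S,7aS)-5-bromo-4,4,7a-trimethyloctahydro-1-benzofuran-2-ol (lactol, anomers) | OC1C[C@H]2C(C)(C)[C@@H](Br)CC[C@]2(C)O1
F2 | step 5 | (1S,2S,4S)-4-bromo-1,3,3-trimethyl-2-(prop-2-en-1-yl)cyclohexan-1-ol | C=CC[C@H]1C(C)(C)[C@@H](Br)CC[C@]1(C)O
F3 | step 5 | (1S,2S,4S)-4-bromo-1,3,3-trimethyl-2-(prop-2-en-1-yl)cyclohexyl 2-methylprop-2-enoate | C=CC[C@H]1C(C)(C)[C@@H](Br)CC[C@]1(C)OC(=O)C(C)=C
F4 | step 5 | (5aS,7S,9aS)-7-bromo-3,6,6,9a-tetramethyl-5a,6,7,8,9,9a-hexahydro-1-benzoxepin-2(5H)-one | CC1=CC[C@H]2C(C)(C)[C@@H](Br)CC[C@]2(C)OC1=O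
F5 | step 5 | (5aS,7S,9aS)-7-bromo-3,6,6,9a-tetramethyl-2-methylidene-2,5,5a,6,7,8,9,9a-octahydro-1-benzoxepine | CC1=CC[C@H]2C(C)(C)[C@@H](Br)CC[C@]2(C)OC1=C
F6 | step 9 | (4S,5aS,7S,9aS)-7-bromo-3,6,6,9a-tetramethyl-2-[(triisopropylsilyloxy)methyl]-4,5,5a,6,7,8,9,9a-octahydro-1-benzoxepin-4-yl methyl carbonate | COC(=O)O[C@H]1C[C@H]2C(C)(C)[C@@H](Br)CC[C@]2(C)OC(CO[Si](C(C)C)(C(C)C)C(C)C)=C1C
F7 | step 1 | rac-[(3aS,5S,7aS)-4,4,7a-trimethyl-2-oxooctahydro-1-benzofuran-5-yl]mercury bromide | O=C1C[C@H]2C(C)(C)[C@@H]([Hg]Br)CC[C@]2(C)O1
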